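The carbocycle (C1–C6) is cut into three two-carbon pieces: C1–C6 from an α-silyloxy aldehyde, C5–C4 from a nitroalkene whose nitro group stands in for the C4 oxygen, and C3–C2 with the hydroxymethyl carbon from a propiolate. One flask joins them: a catalytic anti-Michael addition forms C6–C5 and sets these two stereocentres, the nitronate then adds to the alkynoate (C4–C3), and the allenolate closes C2–C1 by aldol. The feature exploited is the alternating polarity of the ring: oxygen on C1, C6 and C4, and a C2=C3 alkene carrying one exocyclic carbon. The precursor is the set of three components 5, 6 and 7.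

Key step: step 3

Remark 1: ring atoms keep the target numbering throughout (C1 carbonyl carbon, C2 bears CH2OH, C3 olefinic CH, C4 angelate, C5 isopropyl, C6 hydroxytiglate). The target is read as 4S,5S,6S in this numbering, with the substituents on C4, C5 and C6 all cis. An anti Michael adduct becomes a cis C5/C6 pair on ring closure, so the anti adduct is the one required.
Remark 2 (assumption): the (1R,2R) amine–thiourea is taken to give (2S,3S)-8; the mirror-image catalyst is used instead if a pilot run shows the opposite sense.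
Remark 3 (assumption): C4 (nitro) and C1 (carbinol) are drawn as the expected epimers; mixtures there are carried on, since C4 is erased in step 6 and C1 in step 11.
TBS = tert-butyldimethylsilyl.

Step 1
Reactants: 1 isobutyraldehyde; 2 nitromethane
Product: 3 3-methyl-1-nitrobutan-2-ol (racemic)
Conditions: KOtBu (5 mol%), THF/t-BuOH, 0 °C → rt
Reagents that add atoms: none
Why: Base-catalysed Henry (nitroaldol) addition of the nitromethane anion to the aldehyde; the carbinol centre formed is racemic and disappears in step 2.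

Step 2
Reactants: 3 3-methyl-1-nitrobutan-2-ol
Product: 5 (E)-3-methyl-1-nitrobut-1-ene, via mesylate 4 (not isolated)
Conditions: MsCl, Et3N, CH2Cl2, 0 °C
Reagents that add atoms: none
Why: Mesylation followed by E1cB elimination (dehydration of a β-nitro alcohol) should give the conjugated nitroalkene, the E isomer being strongly favoured thermodynamically.

Step 3
Reactants: 5 (E)-3-methyl-1-nitrobut-1-ene; 6 (tert-butyldimethylsilyloxy)acetaldehyde; 7 ethyl propiolate
Product: 9 ethyl (3R,4S,5S,6S)-5-(tert-butyldimethylsilyloxy)-6-hydroxy-3-nitro-4-(propan-2-yl)cyclohex-1-ene-1-carboxylate, via nitro aldehyde 8 (not isolated)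
Conditions: 1-[(1R,2R)-2-aminocyclohexyl]-3-[3,5-bis(trifluoromethyl)phenyl]thiourea (15 mol%), CH2Cl2, rt; then 7, Cs2CO3, −20 → 0 °C; AcOH, −20 °C
Reagents that add atoms: none
Why: Proposed new method: the primary amine of the catalyst turns 6 into its (Z)-enamine (held by an N–H···O contact to the silyloxy oxygen), which adds to the thiourea-bound nitroalkene to give anti adduct 8; Cs2CO3 then forms the nitronate of 8, this adds to the β-carbon of 7 (C4–C3) and the allenolate so produced attacks the tethered aldehyde through its α-carbon (C2–C1), while a second path through the protonated γ-nitro enoate and its extended anion would lead to the same ring. The closest known reactions are the one-flask enamine Michael/nitronate Michael/Horner–Wadsworth–Emmons cyclohexene annulations and nucleophile-triggered Michael–aldol reactions of alkynoates; the untested part is the use of a propiolate as third component so that the aldol carbinol is kept. The single ring closes by a 6-exo-trig aldol addition, the C1 carbonyl lying outside the forming ring. C6 and C5 are set by the catalyst (enamine geometry and shielded face), C4 is expected to settle with nitro trans to isopropyl under base, and C1 is expected to arise from attack anti to the C6 silyloxy group; these last two centres are removed later. The step needs carbon–carbon bond formation to outrun epimerisation at C6 and base-induced dehydration of 9, which the intramolecular aldol, the low temperature and the cold acidic quench are meant to secure.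

Step 4
Reactants: 9 ethyl (3R,4S,5S,6S)-5-(tert-butyldimethylsilyloxy)-6-hydroxy-3-nitro-4-(propan-2-yl)cyclohex-1-ene-1-carboxylate
Product: 10 (1S,4R,5S,6S)-6-(tert-butyldimethylsilyloxy)-2-(hydroxymethyl)-4-nitro-5-(propan-2-yl)cyclohex-2-en-1-ol
Conditions: i-Bu2AlH (4.5 equiv), CH2Cl2, −78 °C; aq. potassium sodium tartrate
Reagents that add atoms: none
Why: Hydride 1,2-reduction of the α,β-unsaturated ester at low temperature should give the allylic alcohol while the aliphatic nitro group and the silyl ether are left alone; reducing the ester before the Nef step removes the doubly activated γ-nitro enoate and no stereocentre is formed.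

Step 5
Reactants: 10 (1S,4R,5S,6S)-6-(tert-butyldimethylsilyloxy)-2-(hydroxymethyl)-4-nitro-5-(propan-2-yl)cyclohex-2-en-1-ol
Product: 11 (3R,4S,5S,6S)-5,6-bis(tert-butyldimethylsilyloxy)-1-[(tert-butyldimethylsilyloxy)methyl]-3-nitro-4-(propan-2-yl)cyclohex-1-ene
Conditions: TBSOTf (2.6 equiv), 2,6-lutidine, CH2Cl2, −78 → 0 °C
Reagents that add atoms: tert-butyldimethylsilyl trifluoromethanesulfonate (TBSOTf), CC(C)(C)[Si](C)(C)OS(=O)(=O)C(F)(F)F
Why: Silyl triflate silylation of both hydroxyls under a hindered pyridine base; because O1 and O6 end up with the same group, any base-induced silyl shift between them in step 3 is of no consequence.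

Step 6
Reactants: 11 (3R,4S,5S,6S)-5,6-bis(tert-butyldimethylsilyloxy)-1-[(tert-butyldimethylsilyloxy)methyl]-3-nitro-4-(propan-2-yl)cyclohex-1-ene
Product: 13 (4S,5S,6R)-4,5-bis(tert-butyldimethylsilyloxy)-3-[(tert-butyldimethylsilyloxy)methyl]-6-(propan-2-yl)cyclohex-2-en-1-one, via potassium nitronate 12 (not isolated)
Conditions: KOtBu (1.05 equiv), THF, −78 °C; then dimethyldioxirane (acetone), −78 → −20 °C
Reagents that add atoms: dimethyldioxirane, CC1(C)OO1
Why: Oxidative Nef reaction: the nitro C–H is by far the most acidic site, the nitronate C=N bond is oxidised by the dioxirane with loss of nitrite, and the ketone appears in a medium free of strong base or acid, which guards the now enolisable C5 centre and the β-silyloxy group at C6.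

Step 7
Reactants: 13 (4S,5S,6R)-4,5-bis(tert-butyldimethylsilyloxy)-3-[(tert-butyldimethylsilyloxy)methyl]-6-(propan-2-yl)cyclohex-2-en-1-one
Product: 14 (1S,4S,5S,6S)-4,5-bis(tert-butyldimethylsilyloxy)-3-[(tert-butyldimethylsilyloxy)methyl]-6-(propan-2-yl)cyclohex-2-en-1-ol
Conditions: LiBH(s-Bu)3, THF, −78 °C; H2O, −78 °C
Reagents that add atoms: none
Why: 1,2-Reduction of a β-substituted cyclohexenone by a bulky trialkylborohydride (the fully substituted β-carbon blocks conjugate reduction); hydride should enter anti to the cis-disposed C5 isopropyl and C6 silyloxy groups, placing the new C4 hydroxyl cis to both (4S).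

Step 8
Reactants: 14 (1S,4S,5S,6S)-4,5-bis(tert-butyldimethylsilyloxy)-3-[(tert-butyldimethylsilyloxy)methyl]-6-(propan-2-yl)cyclohex-2-en-1-ol; 15 angelic acid [(2Z)-2-methylbut-2-enoic acid]
Product: 17 (1S,4S,5S,6S)-4,5-bis(tert-butyldimethylsilyloxy)-3-[(tert-butyldimethylsilyloxy)methyl]-6-(propan-2-yl)cyclohex-2-en-1-yl (2Z)-2-methylbut-2-enoate, via mixed anhydride 16 (not isolated)
Conditions: 15, 2,4,6-trichlorobenzoyl chloride, Et3N, toluene, rt; then 14, 80 °C
Reagents that add atoms: none
Why: Yamaguchi esterification through the mixed anhydride, run without DMAP so that the Z acyl group is not isomerised to the tiglate by reversible conjugate addition of a nucleophilic catalyst; no stereocentre is touched.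

Step 9
Reactants: 17 (1S,4S,5S,6S)-4,5-bis(tert-butyldimethylsilyloxy)-3-[(tert-butyldimethylsilyloxy)methyl]-6-(propan-2-yl)cyclohex-2-en-1-yl (2Z)-2-methylbut-2-enoate
Product: 18 (1S,4S,5S,6R)-4,5-dihydroxy-3-(hydroxymethyl)-6-(propan-2-yl)cyclohex-2-en-1-yl (2Z)-2-methylbut-2-enoate
Conditions: 48% aq. HF, MeCN, 0 °C → rt
Reagents that add atoms: none
Why: Acidic fluoride cleavage of all three silyl ethers (desilylation); the acidic medium should suppress 1,3-acyl migration of the angelate to the cis C6 hydroxyl, and the allylic ester is stable to it.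

Step 10
Reactants: 18 (1S,4S,5S,6R)-4,5-dihydroxy-3-(hydroxymethyl)-6-(propan-2-yl)cyclohex-2-en-1-yl (2Z)-2-methylbut-2-enoate
Product: 19 (1S,4S,5S,6R)-3-[(tert-butyldimethylsilyloxy)methyl]-4,5-dihydroxy-6-(propan-2-yl)cyclohex-2-en-1-yl (2Z)-2-methylbut-2-enoate
Conditions: TBSCl (1.05 equiv), imidazole, CH2Cl2, −20 °C
Reagents that add atoms: tert-butyldimethylsilyl chloride (TBSCl), CC(C)(C)[Si](C)(C)Cl
Why: Sterically controlled silylation: the primary allylic hydroxyl should react far faster with the bulky silyl chloride than the two secondary hydroxyls.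

Step 11
Reactants: 19 (1S,4S,5S,6R)-3-[(tert-butyldimethylsilyloxy)methyl]-4,5-dihydroxy-6-(propan-2-yl)cyclohex-2-en-1-yl (2Z)-2-methylbut-2-enoate
Product: 20 (1S,5S,6R)-3-[(tert-butyldimethylsilyloxy)methyl]-5-hydroxy-4-oxo-6-(propan-2-yl)cyclohex-2-en-1-yl (2Z)-2-methylbut-2-enoate
Conditions: MnO2 (activated, excess), CH2Cl2, rt
Reagents that add atoms: none
Why: Chemoselective allylic alcohol oxidation: MnO2 should oxidise the C1 carbinol next to the C2=C3 alkene to the enone and leave the saturated C6 hydroxyl, which removes the C1 stereocentre under neutral conditions.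

Step 12
Reactants: 6 (tert-butyldimethylsilyloxy)acetaldehyde; 21 ethyl 2-(triphenylphosphoranylidene)propanoate
Product: 22 ethyl (2E)-4-(tert-butyldimethylsilyloxy)-2-methylbut-2-enoate
Conditions: CH2Cl2, rt
Reagents that add atoms: none
Why: Wittig olefination with a stabilised, α-branched ylide should give the trisubstituted E-enoate selectively.

Step 13
Reactants: 22 ethyl (2E)-4-(tert-butyldimethylsilyloxy)-2-methylbut-2-enoate
Product: 23 (2E)-4-(tert-butyldimethylsilyloxy)-2-methylbut-2-enoic acid
Conditions: LiOH·H2O, THF/MeOH/H2O, rt; then 1 M HCl to pH 4, 0 °C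
Reagents that add atoms: lithium hydroxide, [Li+].[OH-]
Why: Saponification of the ethyl ester; the primary silyl ether should withstand aqueous hydroxide at room temperature and a cold, mildly acidic work-up.

Step 14
Reactants: 20 (1S,5S,6R)-3-[(tert-butyldimethylsilyloxy)methyl]-5-hydroxy-4-oxo-6-(propan-2-yl)cyclohex-2-en-1-yl (2Z)-2-methylbut-2-enoate; 23 (2E)-4-(tert-butyldimethylsilyloxy)-2-methylbut-2-enoic acid
Product: 24 (1S,5S,6S)-5-{[(2E)-4-(tert-butyldimethylsilyloxy)-2-methylbut-2-enoyl]oxy}-3-[(tert-butyldimethylsilyloxy)methyl]-4-oxo-6-(propan-2-yl)cyclohex-2-en-1-yl (2Z)-2-methylbut-2-enoate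
Conditions: EDC·HCl, DMAP (0.2 equiv), CH2Cl2, 0 °C → rt
Reagents that add atoms: none
Why: Carbodiimide (Steglich) esterification of the only free hydroxyl; catalytic DMAP at low temperature should acylate O6 without enolising the α-oxygenated ketone, so C6 keeps its configuration.

Step 15
Reactants: 24 (1S,5S,6S)-5-{[(2E)-4-(tert-butyldimethylsilyloxy)-2-methylbut-2-enoyl]oxy}-3-[(tert-butyldimethylsilyloxy)methyl]-4-oxo-6-(propan-2-yl)cyclohex-2-en-1-yl (2Z)-2-methylbut-2-enoate
Product: 25 (1S,5S,6S)-5-{[(2E)-4-hydroxy-2-methylbut-2-enoyl]oxy}-3-(hydroxymethyl)-4-oxo-6-(propan-2-yl)cyclohex-2-en-1-yl (2Z)-2-methylbut-2-enoate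
Conditions: HF·pyridine, pyridine, THF, 0 °C → rt
Reagents that add atoms: none
Why: Buffered fluoride desilylation should remove both primary silyl ethers under near-neutral conditions that avoid acyl migration, ester cleavage and enolisation at C6.

Compound list
1 | isobutyraldehyde | CC(C)C=O | starting material
2 | nitromethane | C[N+](=O)[O-] | starting material
3 | 3-methyl-1-nitrobutan-2-ol (racemic) | CC(C)C(O)C[N+](=O)[O-] | intermediate
4 | 3-methyl-1-nitrobutan-2-yl methanesulfonate (racemic, not isolated) | CC(C)C(OS(C)(=O)=O)C[N+](=O)[O-] | intermediate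
5 | (E)-3-methyl-1-nitrobut-1-ene | CC(C)/C=C/[N+](=O)[O-] | intermediate
6 | (tert-butyldimethylsilyloxy)acetaldehyde | CC(C)(C)[Si](C)(C)OCC=O | starting material
7 | ethyl propiolate | C#CC(=O)OCC | starting material
8 | (2S,3S)-2-(tert-butyldimethylsilyloxy)-4-methyl-3-(nitromethyl)pentanal (anti adduct, not isolated) | O=C[C@@H](O[Si](C)(C)C(C)(C)C)[C@@H](C(C)C)C[N+](=O)[O-] | intermediate
9 | ethyl (3R,4S,5S,6S)-5-(tert-butyldimethylsilyloxy)-6-hydroxy-3-nitro-4-(propan-2-yl)cyclohex-1-ene-1-carboxylate | CCOC(=O)C1=C[C@@H]([N+](=O)[O-])[C@H](C(C)C)[C@H](O[Si](C)(C)C(C)(C)C)[C@H]1O | intermediate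
10 | (1S,4R,5S,6S)-6-(tert-butyldimethylsilyloxy)-2-(hydroxymethyl)-4-nitro-5-(propan-2-yl)cyclohex-2-en-1-ol | OCC1=C[C@@H]([N+](=O)[O-])[C@H](C(C)C)[C@H](O[Si](C)(C)C(C)(C)C)[C@H]1O | intermediate
11 | (3R,4S,5S,6S)-5,6-bis(tert-butyldimethylsilyloxy)-1-[(tert-butyldimethylsilyloxy)methyl]-3-nitro-4-(propan-2-yl)cyclohex-1-ene | CC(C)(C)[Si](C)(C)OCC1=C[C@@H]([N+](=O)[O-])[C@H](C(C)C)[C@H](O[Si](C)(C)C(C)(C)C)[C@H]1O[Si](C)(C)C(C)(C)C | intermediate
12 | potassium nitronate of 11 (C4=N(O)O− K+, not isolated) | CC(C)(C)[Si](C)(C)OCC1=CC(=[N+]([O-])[O-])[C@H](C(C)C)[C@H](O[Si](C)(C)C(C)(C)C)[C@H]1O[Si](C)(C)C(C)(C)C.[K+] | intermediate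
13 | (4S,5S,6R)-4,5-bis(tert-butyldimethylsilyloxy)-3-[(tert-butyldimethylsilyloxy)methyl]-6-(propan-2-yl)cyclohex-2-en-1-one | CC(C)(C)[Si](C)(C)OCC1=CC(=O)[C@H](C(C)C)[C@H](O[Si](C)(C)C(C)(C)C)[C@H]1O[Si](C)(C)C(C)(C)C | intermediate
14 | (1S,4S,5S,6S)-4,5-bis(tert-butyldimethylsilyloxy)-3-[(tert-butyldimethylsilyloxy)methyl]-6-(propan-2-yl)cyclohex-2-en-1-ol | O[C@H]1C=C(CO[Si](C)(C)C(C)(C)C)[C@H](O[Si](C)(C)C(C)(C)C)[C@@H](O[Si](C)(C)C(C)(C)C)[C@H]1C(C)C | intermediate
15 | angelic acid, (2Z)-2-methylbut-2-enoic acid | C/C=C(/C)C(=O)O | starting material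
16 | (2Z)-2-methylbut-2-enoic 2,4,6-trichlorobenzoic anhydride (not isolated) | C/C=C(/C)C(=O)OC(=O)c1c(Cl)cc(Cl)cc1Cl | intermediate
17 | (1S,4S,5S,6S)-4,5-bis(tert-butyldimethylsilyloxy)-3-[(tert-butyldimethylsilyloxy)methyl]-6-(propan-2-yl)cyclohex-2-en-1-yl (2Z)-2-methylbut-2-enoate | C/C=C(/C)C(=O)O[C@H]1C=C(CO[Si](C)(C)C(C)(C)C)[C@H](O[Si](C)(C)C(C)(C)C)[C@@H](O[Si](C)(C)C(C)(C)C)[C@H]1C(C)C | intermediate
18 | (1S,4S,5S,6R)-4,5-dihydroxy-3-(hydroxymethyl)-6-(propan-2-yl)cyclohex-2-en-1-yl (2Z)-2-methylbut-2-enoate | C/C=C(/C)C(=O)O[C@H]1C=C(CO)[C@H](O)[C@@H](O)[C@H]1C(C)C | intermediate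
19 | (1S,4S,5S,6R)-3-[(tert-butyldimethylsilyloxy)methyl]-4,5-dihydroxy-6-(propan-2-yl)cyclohex-2-en-1-yl (2Z)-2-methylbut-2-enoate | C/C=C(/C)C(=O)O[C@H]1C=C(CO[Si](C)(C)C(C)(C)C)[C@H](O)[C@@H](O)[C@H]1C(C)C | intermediate
20 | (1S,5S,6R)-3-[(tert-butyldimethylsilyloxy)methyl]-5-hydroxy-4-oxo-6-(propan-2-yl)cyclohex-2-en-1-yl (2Z)-2-methylbut-2-enoate | C/C=C(/C)C(=O)O[C@H]1C=C(CO[Si](C)(C)C(C)(C)C)C(=O)[C@@H](O)[C@H]1C(C)C | intermediate
21 | ethyl 2-(triphenylphosphoranylidene)propanoate | CCOC(=O)C(C)=P(c1ccccc1)(c1ccccc1)c1ccccc1 | starting material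
22 | ethyl (2E)-4-(tert-butyldimethylsilyloxy)-2-methylbut-2-enoate | CCOC(=O)/C(C)=C/CO[Si](C)(C)C(C)(C)C | intermediate
23 | (2E)-4-(tert-butyldimethylsilyloxy)-2-methylbut-2-enoic acid | OC(=O)/C(C)=C/CO[Si](C)(C)C(C)(C)C | intermediate
24 | (1S,5S,6S)-5-{[(2E)-4-(tert-butyldimethylsilyloxy)-2-methylbut-2-enoyl]oxy}-3-[(tert-butyldimethylsilyloxy)methyl]-4-oxo-6-(propan-2-yl)cyclohex-2-en-1-yl (2Z)-2-methylbut-2-enoate | C/C=C(/C)C(=O)O[C@H]1C=C(CO[Si](C)(C)C(C)(C)C)C(=O)[C@@H](OC(=O)/C(C)=C/CO[Si](C)(C)C(C)(C)C)[C@H]1C(C)C | intermediate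
25 | (1S,5S,6S)-5-{[(2E)-4-hydroxy-2-methylbut-2-enoyl]oxy}-3-(hydroxymethyl)-4-oxo-6-(propan-2-yl)cyclohex-2-en-1-yl (2Z)-2-methylbut-2-enoate | C/C=C(/C)C(=O)O[C@H]1C=C(CO)C(=O)[C@@H](OC(=O)/C(C)=C/CO)[C@H]1C(C)C | target

Total step count: 15. Longest linear sequence: 13 steps (steps 1–11, 14 and 15); steps 12 and 13 form the side-chain branch.

Steps most likely to fail

Step 3 (Proposed new method). What may go wrong: the allenolate is protonated before it cyclises, the C6 centre epimerises under base, or the cyclised product loses water and silanol on the way to an arene. The fallback splits the assembly into isolated stages of known type, setting out from 5 and 6 and returning at 9. The amine–thiourea Michael addition is run alone and 8 is isolated. Nitroalkane 8 is then added to 7 under a catalytic amine base (DBU 10 mol%, MeCN, −20 °C, a known nitroalkane–alkynoate conjugate addition) and quenched early, giving the open-chain ethyl (5S,6S)-6-(tert-butyldimethylsilyloxy)-4-nitro-7-oxo-5-(propan-2-yl)hept-2-enoate F1. Ring closure is then a separate intramolecular Morita–Baylis–Hillman reaction (PMe3 or DABCO, CH2Cl2/t-BuOH, rt): the Lewis base adds reversibly to C3, the ester enolate attacks the aldehyde (C2–C1), and loss of the catalyst restores C2=C3 to give 9.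

Step 6. What may go wrong: oxidant attack on the C2=C3 alkene or at the far end (C2) of the conjugated nitronate, or, once the ketone exists, loss of the C6 silyloxy group and epimerisation at C5 under residual base. The fallback is a reductive two-stage route from 11 back to 13. SnCl2/PhSH/Et3N (MeCN, rt) reduces the secondary nitro group to the oxime of enone 13 F2. Buffered aqueous TiCl3 (NH4OAc, THF/H2O, 0 °C) then cleaves the oxime to 13 under weakly acidic conditions, so neither nitronate oxidation nor base contact with the ketone is needed.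

Step 8. What may go wrong: slow acylation of the hindered C4 hydroxyl and Z-to-E isomerisation of the activated angeloyl group. The fallback builds the angelate double bond on the substrate, from 14 back to 17. Alcohol 14 is esterified with 2-[bis(2,2,2-trifluoroethoxy)phosphoryl]propanoic acid (DCC, CH2Cl2, 0 °C → rt) to the 2-[bis(2,2,2-trifluoroethoxy)phosphoryl]propanoate ester of 14 F3. A Z-selective Horner–Wadsworth–Emmons olefination with acetaldehyde (KN(SiMe3)2, 18-crown-6, THF, −78 °C) then gives 17.

Further compounds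
F1 | step 3 | ethyl (5S,6S)-6-(tert-butyldimethylsilyloxy)-4-nitro-7-oxo-5-(propan-2-yl)hept-2-enoate (E/Z and C4 mixtures) | CCOC(=O)C=CC([N+](=O)[O-])[C@H](C(C)C)[C@H](O[Si](C)(C)C(C)(C)C)C=O
F2 | step 6 | oxime of enone 13 (C4=N–OH, E/Z mixture) | CC(C)(C)[Si](C)(C)OCC1=CC(=NO)[C@H](C(C)C)[C@H](O[Si](C)(C)C(C)(C)C)[C@H]1O[Si](C)(C)C(C)(C)C
F3 | step 8 | 2-[bis(2,2,2-trifluoroethoxy)phosphoryl]propanoate ester of 14 at O4 (epimers at the phosphonate carbon) | CC(C(=O)O[C@H]1C=C(CO[Si](C)(C)C(C)(C)C)[C@H](O[Si](C)(C)C(C)(C)C)[C@@H](O[Si](C)(C)C(C)(C)C)[C@H]1C(C)C)P(=O)(OCC(F)(F)F)OCC(F)(F)F
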